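The easy step comes first: L meets D and gives L.D, which J then carries off through J.L.D towards E.

    L + D → L.D (k1 = 1800 /M/s)
    J + L.D → J.L.D (k2 = 230 /M/s)
    J.L.D → E (k3 = 0.97 /s)
    L + J → L.J (k4 = 72 /M/s)

| setting | elm | oak | ash | maple |
|---|---|---|---|---|
| L | 0.20 mM | 0.20 mM (fed, over 7.50 s) | 0.20 mM | 0.20 mM |
| D | 0.260 mM | 0.260 mM | 0.260 mM | 0.260 mM |
| J | 0.190 mM | 0.190 mM | 0.190 mM | 0.190 mM |
| time | 15 s | 15 s | 15 s |  |
| remark | plug flow through a tube for 15 s, no back-mixing | all but L at the start; L goes in evenly over 7.50 s, the run ends at 15 s | everything together in a closed stirred flask, run for 15 s | one stirred flow tank at steady state, fed with the mixture as stated, mean residence time 15 s |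

1. the set-up with the highest amount of L.D at the outlet or at the end, in percent of the L put in ("none" if the first two lie within 2 percentage points) (elm / oak / ash / maple / none)
2. amount of L.D at the outlet or at the end, in percent of the L put in, elm
3. amount of L.D at the outlet or at the end, in percent of the L put in, oak
4. amount of L.D at the outlet or at the end, in percent of the L put in, ash
5. amount of L.D at the outlet or at the end, in percent of the L put in, maple

- the stated concentrations are those of everything mixed, before any reaction; amounts are the same in each set-up
- the feed brings no volume worth counting
- run time (elm): 15 s

**Two clocks.** At the charged amounts, D takes up L with a make time of 2.14 s. The drain time is 22.9 s: the mean life of L.D against J at its charged amount, one over the rate constant of the J step times that amount. The make time is the shorter clock.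

**Bench rule.** Treat both steps as pseudo-first-order, let L become L.D after one make time, then let the drain clock run. Elm and ash share one history, a slice of plug flow ageing like the closed flask, so both get 57.0 %. In oak, L arrives on average 3.75 s later, which gives 67.1 %. In maple, the tank form of the same two clocks gives 52.9 %.

**Where it stops.** The rule holds D at its charge, yet L is the limiting reagent at only 0.769 of D. Full take-up of L leaves D at 0.0600 mM, where the make time is 9.26 s, longer than at the start and 0.404 of the drain time. The rule holds J at its charge as well, though the J step and the L + J step both use J up. So my figures are estimates, and oak's lead of 10 percentage points is one too. I commit to the order: oak, then elm level with ash, then maple.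

**The forecast.** It names oak, with elm 61 %, oak 64.7 %, ash 61 % and maple 49.8 %, on the ground that “dosing keeps L low, so L.D forms later and has less time to be consumed”. My elm figure is lower; my oak and maple figures are higher.

**The result.** Oak gives the most L.D, 63.9 %, against 61.0 % for elm, 61.0 % for ash and 49.6 % for maple, and the drain clock had said 67.1 % for oak. At the end, oak still holds 8.51 % of its L unbound, elm 4.17 %. A neighbour of oak charged with 0.76 mM of J has a drain time of 5.72 s, a quarter of oak's, and the same clock gives 20.3 %. That neighbour ends with 54.2 % as E and 23.0 % as L.D.

The numbers were set for the occasion; the run is a simulation.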